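**Retrosynthetic overview**
- Endgame: target ← reduction of a C3 pyrrolidine amide ← nickel/photoredox arylation of the CH2OH arm on C4 with 4-bromo-1,2-dimethoxybenzene ← aminolysis of a cis-fused 6-aryl furo[3,4-c]furan-1-one ← loss of an angular ester.
- Key disconnection: the oxolane is cut at O1–C5H2 (the ring-closing bond) and at C2–C3, giving 3,4,5-trimethoxybenzaldehyde and ethyl (1S,5R)-2-oxo-3-oxabicyclo[3.1.0]hexane-1-carboxylate; forward, this is an iodide-relayed, strain-releasing (3+2) ring expansion.
- Enabling feature: in the oxolane ring (O1, C2–C5) the unsubstituted methylene C5 and C3 are 1,3-related through the stereocentre C4, and the cis one-carbon arms on C3 (the CH2OH carbon) and C4 (the benzylic CH2) can be tied as a γ-lactone. C3–C4–C5 therefore map onto the cyclopropane of a 3-oxabicyclo[3.1.0]hexan-2-one, whose bond between the carbonyl-bearing carbon and the CH2 is a latent C3 enolate / C5 electrophile.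
- Ring order: cyclopropane and γ-lactone (step 1) → oxolane closed at O1–C5 while the cyclopropane is consumed (step 2) → γ-lactone opened (step 4).
- Stereochemistry: C4 comes from (R)-epichlorohydrin; C3 and C2 are set in the key step (cis ring fusion, aryl on the convex face); later steps touch no stereocentre.

Key step: step 2

Remark: locants O1 and C2–C5 are those of the oxolane ring of the target; 3a, 6 and 6a are those of the furo[3,4-c]furan-1-one. ppy = 2-phenylpyridinato, dtbbpy = 4,4'-di-tert-butyl-2,2'-bipyridine.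
Assumption: the benzoxazolium salt of step 5 is 5,7-di-tert-butyl-3-phenyl-1,3-benzoxazol-3-ium tetrafluoroborate.

**Step 1**
Reactants: 1 (R)-epichlorohydrin; 2 diethyl malonate
Product: 4 ethyl (1S,5R)-2-oxo-3-oxabicyclo[3.1.0]hexane-1-carboxylate, via epoxide-bearing malonate 3 (not isolated)
Conditions: NaOEt (1.0 equiv), EtOH, 0 °C → reflux
Reagents that add atoms: none
Why: Known malonate/epichlorohydrin cyclopropanation–lactonisation, in which the malonate anion opens the epoxide at CH2, the alkoxide re-closes an epoxide by expelling chloride (Payne-type transposition, 3), and 3-exo-tet SN2 opening of that epoxide with inversion followed by lactonisation fixes C5 as R and, through the obligatory cis fusion, C1 as S.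

**Step 2**
Reactants: 4 ethyl (1S,5R)-2-oxo-3-oxabicyclo[3.1.0]hexane-1-carboxylate; 5 3,4,5-trimethoxybenzaldehyde
Product: 8 ethyl (3aS,6S,6aR)-1-oxo-6-(3,4,5-trimethoxyphenyl)tetrahydro-1H,3H-furo[3,4-c]furan-6a(6H)-carboxylate (cis-fused; aryl on the convex face, cis to the angular ester), via iodomethyl lactone magnesium enolate 6 (not isolated), via iodo aldolate 7 (not isolated)
Conditions: MgI2 (0.5 equiv), 4 Å MS, THF, 65 °C
Reagents that add atoms: none
Why: Proposed new method: MgI2 chelates the lactone and ester carbonyls of 4 and iodide opens the strained C1–C6 bond by SN2 attack at the unsubstituted cyclopropane carbon C6, giving the chelated malonate-type enolate 6, which adds reversibly to aldehyde 5, after which the alkoxide of aldolate 7 displaces the primary iodide and returns iodide to the cycle, so that the oxolane ring is closed by forming its O1–C5H2 bond. The closest known reaction type is the MgI2-mediated ring expansion of acceptor cyclopropanes with C=X partners (spirocyclopropyl oxindoles with imines, methylenecyclopropyl amides with aldehydes, cyclopropane-1,1-diesters with nitrones), which follows the same sequence of halide opening, addition and heteroatom alkylation. The ring closure is a 5-exo-tet Williamson etherification. The quaternary centre C6a is controlled by the resident centre C3a, because only an aldolate whose carbinol carbon is cis to the iodomethyl arm can reach it and the two five-membered rings can only be cis-fused, while every other aldolate returns to 6 by retro-aldol cleavage, which makes the step a dynamic, stereoconvergent funnel. The aryl-bearing centre C6 is set in the same closure, which should be faster for the aldolate that places the aryl group on the convex face, flanked by two flat carbonyl groups and away from the lactone ring and the iodomethyl arm. The step needs opening at C6 and not at the ring-fusion carbon C5 or by alkyl–oxygen cleavage of the lactone, which is secured because C6 is the only unhindered primary cyclopropane carbon whose departure leaves a doubly stabilised enolate and because lactone cleavage by iodide is reversible and unproductive.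

**Step 3**
Reactants: 8 ethyl (3aS,6S,6aR)-1-oxo-6-(3,4,5-trimethoxyphenyl)tetrahydro-1H,3H-furo[3,4-c]furan-6a(6H)-carboxylate
Product: 9 (3aS,6R,6aR)-6-(3,4,5-trimethoxyphenyl)tetrahydro-1H,3H-furo[3,4-c]furan-1-one (cis-fused; aryl trans to the lactone carbonyl carbon)
Conditions: LiCl, H2O, DMSO, 140 °C
Reagents that add atoms: none
Why: Krapcho dealkoxycarbonylation, in which chloride dealkylates the ethyl ester, the carboxylate loses CO2 and the lactone enolate is protonated at the ring-fusion carbon, where only the cis-fused bicycle is possible, so the new C6a–H should end up on the convex face.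

**Step 4**
Reactants: 9 (3aS,6R,6aR)-6-(3,4,5-trimethoxyphenyl)tetrahydro-1H,3H-furo[3,4-c]furan-1-one
Product: 10 [(2R,3R,4R)-4-(hydroxymethyl)-2-(3,4,5-trimethoxyphenyl)oxolan-3-yl](pyrrolidin-1-yl)methanone
Conditions: pyrrolidine (excess), 2-pyridone (20 mol %), THF, 50 °C
Reagents that add atoms: pyrrolidine, C1CCNC1
Why: Aminolysis of a γ-lactone by a secondary amine under mild bifunctional (2-pyridone) catalysis opens the lactone without touching a stereocentre and makes the two one-carbon arms on C3 (amide) and C4 (free CH2OH) chemically distinct.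

**Step 5**
Reactants: 10 [(2R,3R,4R)-4-(hydroxymethyl)-2-(3,4,5-trimethoxyphenyl)oxolan-3-yl](pyrrolidin-1-yl)methanone; 11 4-bromo-1,2-dimethoxybenzene
Product: 13 [(2R,3R,4S)-4-(3,4-dimethoxybenzyl)-2-(3,4,5-trimethoxyphenyl)oxolan-3-yl](pyrrolidin-1-yl)methanone, via benzoxazoline adduct 12 (not isolated)
Conditions: 5,7-di-tert-butyl-3-phenylbenzoxazolium tetrafluoroborate, pyridine, MTBE, rt; then 11, [Ir(ppy)2(dtbbpy)]PF6 (1.5 mol %), NiBr2(dtbbpy) (5 mol %), quinuclidine, DMA–MTBE, 450 nm LEDs, rt
Reagents that add atoms: none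
Why: Nickel/photoredox deoxygenative arylation of a primary alcohol through its benzoxazolium adduct, in which oxidation and β-scission of 12 give the primary radical at the CH2 on C4, which is captured by the aryl–nickel species from 11 and coupled by reductive elimination, and since the radical is not at a stereocentre C2, C3 and C4 stay as set.

**Step 6**
Reactants: 13 [(2R,3R,4S)-4-(3,4-dimethoxybenzyl)-2-(3,4,5-trimethoxyphenyl)oxolan-3-yl](pyrrolidin-1-yl)methanone
Product: 14 [(2R,3S,4S)-4-(3,4-dimethoxybenzyl)-2-(3,4,5-trimethoxyphenyl)oxolan-3-yl]methanol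
Conditions: LiH2NBH3, THF, 0 → 23 °C; then aq. NH4Cl
Reagents that add atoms: none
Why: Lithium amidotrihydroborate reduction of a tertiary amide to the primary alcohol (hydride addition, C–N cleavage, second hydride addition), a weakly basic, non-enolising method that should avoid both epimerisation at C3 and β-elimination of the ring oxygen.

**Compound list**
1 | (R)-epichlorohydrin [(2R)-2-(chloromethyl)oxirane] | ClC[C@H]1CO1 | starting material
2 | diethyl malonate | CCOC(=O)CC(=O)OCC | starting material
3 | diethyl 2-{[(2R)-oxiran-2-yl]methyl}propanedioate | CCOC(=O)C(C[C@@H]1CO1)C(=O)OCC | intermediate (not isolated)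
4 | ethyl (1S,5R)-2-oxo-3-oxabicyclo[3.1.0]hexane-1-carboxylate | O1C[C@@H]2C[C@]2(C(=O)OCC)C1=O | intermediate
5 | 3,4,5-trimethoxybenzaldehyde | COc1cc(C=O)cc(OC)c1OC | starting material
6 | iodomagnesium enolate of ethyl (4R)-4-(iodomethyl)-2-oxooxolane-3-carboxylate | CCOC(=O)C1=C(O[Mg]I)OC[C@@H]1CI | intermediate (not isolated)
7 | iodomagnesium alkoxide of ethyl (3R,4R)-3-[(S)-hydroxy(3,4,5-trimethoxyphenyl)methyl]-4-(iodomethyl)-2-oxooxolane-3-carboxylate | O1C[C@H](CI)[C@@]([C@@H](O[Mg]I)c2cc(OC)c(OC)c(OC)c2)(C(=O)OCC)C1=O | intermediate (not isolated)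
8 | ethyl (3aS,6S,6aR)-1-oxo-6-(3,4,5-trimethoxyphenyl)tetrahydro-1H,3H-furo[3,4-c]furan-6a(6H)-carboxylate | O1C[C@@H]2CO[C@@H](c3cc(OC)c(OC)c(OC)c3)[C@]2(C(=O)OCC)C1=O | intermediate
9 | (3aS,6R,6aR)-6-(3,4,5-trimethoxyphenyl)tetrahydro-1H,3H-furo[3,4-c]furan-1-one | O1C[C@@H]2CO[C@@H](c3cc(OC)c(OC)c(OC)c3)[C@@H]2C1=O | intermediate
10 | [(2R,3R,4R)-4-(hydroxymethyl)-2-(3,4,5-trimethoxyphenyl)oxolan-3-yl](pyrrolidin-1-yl)methanone | OC[C@@H]1CO[C@@H](c2cc(OC)c(OC)c(OC)c2)[C@@H]1C(=O)N1CCCC1 | intermediate
11 | 4-bromo-1,2-dimethoxybenzene | COc1ccc(Br)cc1OC | starting material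
12 | [(2R,3R,4S)-4-{[(5,7-di-tert-butyl-3-phenyl-2,3-dihydro-1,3-benzoxazol-2-yl)oxy]methyl}-2-(3,4,5-trimethoxyphenyl)oxolan-3-yl](pyrrolidin-1-yl)methanone (both epimers at the aminal carbon) | CC(C)(C)c1cc(C(C)(C)C)c2OC(OC[C@@H]3CO[C@@H](c4cc(OC)c(OC)c(OC)c4)[C@@H]3C(=O)N3CCCC3)N(c3ccccc3)c2c1 | intermediate (not isolated)
13 | [(2R,3R,4S)-4-(3,4-dimethoxybenzyl)-2-(3,4,5-trimethoxyphenyl)oxolan-3-yl](pyrrolidin-1-yl)methanone | COc1ccc(C[C@@H]2CO[C@@H](c3cc(OC)c(OC)c(OC)c3)[C@@H]2C(=O)N2CCCC2)cc1OC | intermediate
14 | [(2R,3S,4S)-4-(3,4-dimethoxybenzyl)-2-(3,4,5-trimethoxyphenyl)oxolan-3-yl]methanol | COc1ccc(C[C@@H]2CO[C@@H](c3cc(OC)c(OC)c(OC)c3)[C@@H]2CO)cc1OC | target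

Total step count: 6. Longest linear sequence: 6 steps (1/2 → 4 → 8 → 9 → 10 → 13 → 14).

**Steps most likely to fail**

1. Step 2 (Proposed new method). Iodide may divert into reversible alkyl–oxygen cleavage of the lactone without aldol turnover. Retro-aldol equilibration may be too slow, so that aldolates that cannot close accumulate. The closure may discriminate poorly between the two faces at the aryl-bearing carbon, and long heating with iodide could erode enantiopurity by exchange of the two CH2 arms on C3a. The fallback makes the same O1–C5 bond by known chemistry in the enantiomeric lactone series, because the classical sequence closes the oxolane through the lactone methylene and not through the cyclopropane methylene. It sets out from 2: with (S)-epichlorohydrin and NaOEt it gives ethyl (1R,5S)-2-oxo-3-oxabicyclo[3.1.0]hexane-1-carboxylate F1. Copper-catalysed (CuI) homoconjugate addition of (3,4-dimethoxyphenyl)magnesium bromide, made from 11, opens the cyclopropane to ethyl (4S)-4-(3,4-dimethoxybenzyl)-2-oxooxolane-3-carboxylate F2. Krapcho dealkoxycarbonylation gives (4S)-4-(3,4-dimethoxybenzyl)oxolan-2-one F3. Its lithium enolate (LiHMDS, THF, −78 °C) adds to 5 anti to the benzyl group to give (3R,4S)-4-(3,4-dimethoxybenzyl)-3-[(R)-hydroxy(3,4,5-trimethoxyphenyl)methyl]oxolan-2-one F4, the carbinol epimer being removed by chromatography. Aminolysis with pyrrolidine gives (2R,3S)-3-(3,4-dimethoxybenzyl)-4-hydroxy-2-[(R)-hydroxy(3,4,5-trimethoxyphenyl)methyl]-1-(pyrrolidin-1-yl)butan-1-one F5. Selective sulfonylation of the primary alcohol (TsCl, pyridine, 0 °C) gives (2S,3R)-2-(3,4-dimethoxybenzyl)-3-[(R)-hydroxy(3,4,5-trimethoxyphenyl)methyl]-4-oxo-4-(pyrrolidin-1-yl)butyl 4-methylbenzenesulfonate F6. NaH in THF then closes the oxolane by 5-exo-tet displacement, and the route is rejoined at 13.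

2. Step 5. Oxidative addition of the electron-rich aryl bromide to nickel may be slow, so that the primary radical is lost to hydrogen-atom abstraction (net deoxygenation) or to intramolecular hydrogen transfer from the benzylic C2–H; relactonisation of 10 before adduct formation is a further loss channel. The fallback is a polar organozinc coupling that sets out from 9. Saponification (NaOH, aq. THF) and alkylation of the carboxylate (BnBr, DMF) give benzyl (2R,3R,4R)-4-(hydroxymethyl)-2-(3,4,5-trimethoxyphenyl)oxolane-3-carboxylate F7. Appel iodination (I2, PPh3, imidazole, 0 °C) gives benzyl (2R,3R,4S)-4-(iodomethyl)-2-(3,4,5-trimethoxyphenyl)oxolane-3-carboxylate F8. Zinc insertion (Zn dust, DMA) and Negishi coupling with 11 (Pd(OAc)2, SPhos) give benzyl (2R,3R,4S)-4-(3,4-dimethoxybenzyl)-2-(3,4,5-trimethoxyphenyl)oxolane-3-carboxylate F9. LiAlH4 reduction of the ester rejoins the route at 14.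

3. Step 3. At 140 °C the transient lactone enolate may expel the ring oxygen (E1cB opening of the oxolane to an α-arylidene lactone) instead of being protonated. The fallback decarboxylates through the neutral acid and sets out from 8. LiOH (aq. THF) followed by acidification to pH 2 gives (3aS,6S,6aR)-1-oxo-6-(3,4,5-trimethoxyphenyl)tetrahydro-1H,3H-furo[3,4-c]furan-6a(6H)-carboxylic acid F10; relactonisation can only engage the carboxyl group cis to the hydroxymethyl arm. Heating F10 in toluene at 110 °C should expel CO2 through the cyclic six-membered transition state of a β-oxo acid, without a free enolate, and rejoin the route at 9.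

**Further compounds**
F1 | step 2 | ethyl (1R,5S)-2-oxo-3-oxabicyclo[3.1.0]hexane-1-carboxylate | O1C[C@H]2C[C@@]2(C(=O)OCC)C1=O
F2 | step 2 | ethyl (4S)-4-(3,4-dimethoxybenzyl)-2-oxooxolane-3-carboxylate (C3 epimers) | O1C[C@@H](Cc2ccc(OC)c(OC)c2)C(C(=O)OCC)C1=O
F3 | step 2 | (4S)-4-(3,4-dimethoxybenzyl)oxolan-2-one | O1C[C@@H](Cc2ccc(OC)c(OC)c2)CC1=O
F4 | step 2 | (3R,4S)-4-(3,4-dimethoxybenzyl)-3-[(R)-hydroxy(3,4,5-trimethoxyphenyl)methyl]oxolan-2-one | O1C[C@@H](Cc2ccc(OC)c(OC)c2)[C@H]([C@@H](O)c2cc(OC)c(OC)c(OC)c2)C1=O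
F5 | step 2 | (2R,3S)-3-(3,4-dimethoxybenzyl)-4-hydroxy-2-[(R)-hydroxy(3,4,5-trimethoxyphenyl)methyl]-1-(pyrrolidin-1-yl)butan-1-one | OC[C@@H](Cc1ccc(OC)c(OC)c1)[C@H]([C@@H](O)c1cc(OC)c(OC)c(OC)c1)C(=O)N1CCCC1
F6 | step 2 | (2S,3R)-2-(3,4-dimethoxybenzyl)-3-[(R)-hydroxy(3,4,5-trimethoxyphenyl)methyl]-4-oxo-4-(pyrrolidin-1-yl)butyl 4-methylbenzenesulfonate | Cc1ccc(cc1)S(=O)(=O)OC[C@@H](Cc1ccc(OC)c(OC)c1)[C@H]([C@@H](O)c1cc(OC)c(OC)c(OC)c1)C(=O)N1CCCC1
F7 | step 5 | benzyl (2R,3R,4R)-4-(hydroxymethyl)-2-(3,4,5-trimethoxyphenyl)oxolane-3-carboxylate | OC[C@@H]1CO[C@@H](c2cc(OC)c(OC)c(OC)c2)[C@@H]1C(=O)OCc1ccccc1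
F8 | step 5 | benzyl (2R,3R,4S)-4-(iodomethyl)-2-(3,4,5-trimethoxyphenyl)oxolane-3-carboxylate | IC[C@@H]1CO[C@@H](c2cc(OC)c(OC)c(OC)c2)[C@@H]1C(=O)OCc1ccccc1
F9 | step 5 | benzyl (2R,3R,4S)-4-(3,4-dimethoxybenzyl)-2-(3,4,5-trimethoxyphenyl)oxolane-3-carboxylate | COc1ccc(C[C@@H]2CO[C@@H](c3cc(OC)c(OC)c(OC)c3)[C@@H]2C(=O)OCc2ccccc2)cc1OC
F10 | step 3 | (3aS,6S,6aR)-1-oxo-6-(3,4,5-trimethoxyphenyl)tetrahydro-1H,3H-furo[3,4-c]furan-6a(6H)-carboxylic acid | O1C[C@@H]2CO[C@@H](c3cc(OC)c(OC)c(OC)c3)[C@]2(C(=O)O)C1=O
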